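The oxolane is disconnected at O1–C5 and C2–C3. O1–C2 with its aryl group is the carbonyl group of a protected vanillin, and C3–C4–C5 is a cyclopropane. Because the hydroxymethyl arm on C3 and the carbinol arm on C4 are cis, they can be tied as a γ-lactone, so the precursor is an enantiopure, exo-aryl 2-oxo-3-oxabicyclo[3.1.0]hexane-1-carboxylate. An iodide-relayed, strain-driven formal [3+2] annulation inserts the aldehyde C=O into the C3–C5 cyclopropane bond, making O1–C5 and C2–C3 in one operation. The single catalyst-set carbinol centre is relayed to the ring-fusion centres and then to C2 and C3. Decarboxylation and one hydride step finish the synthesis.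

Key step: step 5

Remark: target positions are named by the oxolane ring (O1, C2 aryl, C3 CH2OH, C4 carbinol arm, C5 H2); (−)-MIB is taken to deliver the vinyl group to the Si face as it does for alkylzinc reagents, and its enantiomer would be used if the sense proved reversed.

Step 1
Reactants: 1 vanillin
Product: 2 4-formyl-2-methoxyphenyl pivalate
Conditions: PivCl, Et3N, DMAP (cat.), CH2Cl2, 0 °C to rt
Reagents that add atoms: pivaloyl chloride, CC(C)(C)C(=O)Cl
Why: Base-mediated O-acylation of the phenol (ester formation); the pivalate should survive every step until the last, lowers the donor strength of the ring so that the benzylic C–O bonds made later are not ionised by Lewis acids, and no stereocentre is formed.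

Step 2
Reactants: 2 4-formyl-2-methoxyphenyl pivalate, 3 vinylmagnesium bromide
Product: 4 4-[(1S)-1-hydroxyprop-2-en-1-yl]-2-methoxyphenyl pivalate
Conditions: 3 (2.4 equiv), ZnCl2 (1.2 equiv), Et2O, 0 °C, then 1,4-dioxane and filtration (divinylzinc); (−)-MIB [(2S)-3-exo-morpholinoisoborneol, 5 mol %], 2, toluene, 0 °C; aqueous work-up
Reagents that add atoms: none
Why: Amino-alcohol-catalysed enantioselective 1,2-addition of a vinylzinc reagent to an aromatic aldehyde, in which the chiral zinc aminoalkoxide delivers the vinyl group to the Si face and so sets the (S)-carbinol centre under catalyst control, while the aryl ester is inert to organozinc reagents.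

Step 3
Reactants: 4 4-[(1S)-1-hydroxyprop-2-en-1-yl]-2-methoxyphenyl pivalate, 5 methyl malonyl chloride (methyl 3-chloro-3-oxopropanoate)
Product: 6 methyl (1S)-1-[3-methoxy-4-(pivaloyloxy)phenyl]prop-2-en-1-yl malonate
Conditions: pyridine, CH2Cl2, 0 °C
Reagents that add atoms: none
Why: Esterification of the secondary alcohol by the acid chloride with retention at the carbinol centre; it brings in the carbon that becomes C3 of the oxolane together with its future hydroxymethyl carbon.

Step 4
Reactants: 6 methyl (1S)-1-[3-methoxy-4-(pivaloyloxy)phenyl]prop-2-en-1-yl malonate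
Product: 8 methyl (1R,4S,5S)-4-[3-methoxy-4-(pivaloyloxy)phenyl]-2-oxo-3-oxabicyclo[3.1.0]hexane-1-carboxylate (aryl exo), via phenyliodonium ylide 7 (not isolated)
Conditions: PhI(OAc)2, MgO, Rh2(OAc)4 (2 mol %), 4 Å molecular sieves, CH2Cl2, 30 °C
Reagents that add atoms: none
Why: Oxidation of the malonate by PhI(OAc)2 gives phenyliodonium ylide 7, from which Rh2(OAc)4 forms a metal carbene that adds to the tethered vinyl group (intramolecular cyclopropanation of an allyl malonate); the two ring-fusion centres are set by substrate control from the carbinol centre, because the transition state that keeps the carbinol H eclipsed with the alkene (least allylic 1,3-strain) places the aryl group exo, anti to the cyclopropane CH2.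

Step 5
Reactants: 8 methyl (1R,4S,5S)-4-[3-methoxy-4-(pivaloyloxy)phenyl]-2-oxo-3-oxabicyclo[3.1.0]hexane-1-carboxylate, 2 4-formyl-2-methoxyphenyl pivalate
Product: 11 methyl (3S,3aR,6R,6aS)-3,6-bis[3-methoxy-4-(pivaloyloxy)phenyl]-1-oxotetrahydro-1H,3H-furo[3,4-c]furan-6a-carboxylate (cis-fused and both aryl groups exo), via iodo enolate 9 (not isolated), via iodo aldolate 10 (not isolated)
Conditions: MgI2 (30 mol %), 2 (1.5 equiv), THF, 65 °C
Reagents that add atoms: none
Why: Proposed new method: iodide opens the doubly activated cyclopropane of 8 by SN2 attack at its CH2 carbon (C6) and frees the magnesium-chelated malonate-type enolate 9, which adds to the carbonyl carbon of 2 to give aldolate 10; the alkoxide of 10 then displaces iodide from the same CH2 carbon and returns MgI2, so the aldehyde C=O is inserted into the strained C1–C6 bond in a formal [3+2] annulation. The closest known reaction types are the MgI2-promoted ring expansion of activated cyclopropanes with aldimines to pyrrolidines (homoconjugate addition, Mannich addition, N-alkylation) and the Lewis-acid [3+2] cycloaddition of donor–acceptor cyclopropanes with aldehydes, whereas an acceptor-only, lactone-fused cyclopropane with an aldehyde has not been shown. The oxolane ring closes by 5-exo-tet O-alkylation after an intermolecular aldol addition, and the release of cyclopropane strain together with the irreversible etherification should pull the reversible aldol step forward. The new quaternary centre (C-6a) is fixed by the existing lactone ring, because only the aldolate with the new C–C bond cis to the CH2I arm can cyclise, which gives the cis-fused bicycle. The aryl-bearing centre (C-6) is set by substrate control, since the equilibrating aldolates should close faster with the aryl group on the convex (exo) face. The step needs iodide attack at CH2 and not at the ring CH or the benzylic lactone C–O bond; the unhindered primary carbon and the overlap of the C1–C6 bond with both carbonyl groups should secure the first, and the electron-poor pivaloyloxy-substituted ring should suppress benzylic ionisation.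

Step 6
Reactants: 11 methyl (3S,3aR,6R,6aS)-3,6-bis[3-methoxy-4-(pivaloyloxy)phenyl]-1-oxotetrahydro-1H,3H-furo[3,4-c]furan-6a-carboxylate
Product: 12 (3S,3aR,6S,6aS)-3,6-bis[3-methoxy-4-(pivaloyloxy)phenyl]tetrahydro-1H,3H-furo[3,4-c]furan-1-one
Conditions: LiCl, H2O, DMSO, 130 °C
Reagents that add atoms: none
Why: Krapcho dealkoxycarbonylation (chloride SN2 at the ester methyl group, loss of CO2, protonation of the lactone enolate); the proton can only arrive on the face that keeps the two five-membered rings cis-fused, so C-6a is fixed by the ring fusion, and the change of the C-6 descriptor from R to S is a priority effect only.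

Step 7
Reactants: 12 (3S,3aR,6S,6aS)-3,6-bis[3-methoxy-4-(pivaloyloxy)phenyl]tetrahydro-1H,3H-furo[3,4-c]furan-1-one
Product: 13 target
Conditions: LiAlH4 (excess), THF, 0 °C to rt; work-up with aqueous KNaC4H4O6 and NH4Cl at pH 7
Reagents that add atoms: none
Why: Hydride reduction of the γ-lactone to the 1,4-diol with concurrent reductive cleavage of both aryl pivalates; all C–O bonds at the stereocentres stay intact, so the configuration of 12 is carried into the target, and the neutral work-up avoids acid-induced cyclisation of the benzylic alcohol onto the primary alcohol.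

Compound list
1 | vanillin (4-hydroxy-3-methoxybenzaldehyde) | COc1cc(C=O)ccc1O | starting material
2 | 4-formyl-2-methoxyphenyl pivalate | COc1cc(C=O)ccc1OC(=O)C(C)(C)C | intermediate
3 | vinylmagnesium bromide | C=C[Mg]Br | starting material
4 | 4-[(1S)-1-hydroxyprop-2-en-1-yl]-2-methoxyphenyl pivalate | C=C[C@H](O)c1ccc(OC(=O)C(C)(C)C)c(OC)c1 | intermediate
5 | methyl malonyl chloride (methyl 3-chloro-3-oxopropanoate) | COC(=O)CC(=O)Cl | starting material
6 | methyl (1S)-1-[3-methoxy-4-(pivaloyloxy)phenyl]prop-2-en-1-yl malonate | COC(=O)CC(=O)O[C@@H](C=C)c1ccc(OC(=O)C(C)(C)C)c(OC)c1 | intermediate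
7 | phenyliodonium ylide of 6 (ylide carbon between the two ester carbonyl groups) | COC(=O)[C-]([I+]c1ccccc1)C(=O)O[C@@H](C=C)c1ccc(OC(=O)C(C)(C)C)c(OC)c1 | intermediate
8 | methyl (1R,4S,5S)-4-[3-methoxy-4-(pivaloyloxy)phenyl]-2-oxo-3-oxabicyclo[3.1.0]hexane-1-carboxylate (aryl trans to the cyclopropane CH2) | COC(=O)[C@@]12C[C@@H]1[C@@H](c1ccc(OC(=O)C(C)(C)C)c(OC)c1)OC2=O | intermediate
9 | iodomagnesium enolate of methyl (4S,5S)-4-(iodomethyl)-5-[3-methoxy-4-(pivaloyloxy)phenyl]-2-oxooxolane-3-carboxylate (aryl and CH2I trans) | COC(=O)C1=C(O[Mg]I)O[C@H](c2ccc(OC(=O)C(C)(C)C)c(OC)c2)[C@H]1CI | intermediate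
10 | iodomagnesium aldolate of 9 and 2 (new C–C bond cis to the CH2I arm, carbinolate carbon configured as C-6 of 11) | COC(=O)[C@]1([C@H](O[Mg]I)c2ccc(OC(=O)C(C)(C)C)c(OC)c2)C(=O)O[C@H](c2ccc(OC(=O)C(C)(C)C)c(OC)c2)[C@H]1CI | intermediate
11 | methyl (3S,3aR,6R,6aS)-3,6-bis[3-methoxy-4-(pivaloyloxy)phenyl]-1-oxotetrahydro-1H,3H-furo[3,4-c]furan-6a-carboxylate | O=C1O[C@H](c3ccc(OC(=O)C(C)(C)C)c(OC)c3)[C@H]2CO[C@H](c3ccc(OC(=O)C(C)(C)C)c(OC)c3)[C@@]12C(=O)OC | intermediate
12 | (3S,3aR,6S,6aS)-3,6-bis[3-methoxy-4-(pivaloyloxy)phenyl]tetrahydro-1H,3H-furo[3,4-c]furan-1-one | O=C1O[C@H](c3ccc(OC(=O)C(C)(C)C)c(OC)c3)[C@H]2CO[C@H](c3ccc(OC(=O)C(C)(C)C)c(OC)c3)[C@@H]12 | intermediate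
13 | 4-[(2S,3R,4R)-4-[(S)-hydroxy(4-hydroxy-3-methoxyphenyl)methyl]-3-(hydroxymethyl)oxolan-2-yl]-2-methoxyphenol | COc1cc([C@@H](O)[C@H]2CO[C@H](c3ccc(O)c(OC)c3)[C@H]2CO)ccc1O | target

Total step count: 7. Longest linear sequence: 7 steps (vanillin to 13; aldehyde 2 enters twice, in steps 2 and 5).

Steps most likely to fail

Step 5 (key step). The aldol equilibrium may lie on the side of enolate 9, so that the cyclopropane simply re-closes and nothing turns over. Reversible ionisation of the benzylic lactone C–O bond may erode the configuration at that carbon, and the aldolates may close with poor exo/endo selection at the new aryl-bearing carbon.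

Step 4. The carbene may add to the electron-rich arene (ring expansion) instead of the vinyl group, or the cyclopropanation may give poor exo/endo selectivity. The fallback sets out from 6 and comes back at 8 by a radical route. α-Iodination (N-iodosuccinimide, Mg(ClO4)2 cat., EtOAc) should give the iodomalonate F1. Iodine-atom-transfer radical cyclisation of the iodomalonate F1 (Bu3SnSnBu3 cat., hν, benzene, 80 °C) closes the lactone by 5-exo-trig attack of the malonyl radical on the vinyl group. It should give the trans iodomethyl lactone F2 through a chair-like transition state with the aryl group pseudo-equatorial. DBU (THF, 0 °C) should then close the cyclopropane of the trans iodomethyl lactone F2 by 3-exo-tet C-alkylation to give 8.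

Step 2. Residual magnesium salts may promote an uncatalysed background addition and erode the enantioselectivity, or vinyl transfer from the zinc reagent made in the flask may be sluggish. The fallback sets out from 2 and comes back at 4. Direct addition of 3 (THF, −78 °C) should give the racemic allylic alcohol F3. Lipase-catalysed kinetic resolution of the racemic allylic alcohol F3 (Candida antarctica lipase B, vinyl acetate, hexane, 30 °C) should acylate the (R)-enantiomer to the (R)-acetate F4 and leave the (S)-alcohol 4, which is separated by chromatography.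

Further compounds
F1 | step 4 | methyl (1S)-1-[3-methoxy-4-(pivaloyloxy)phenyl]prop-2-en-1-yl 2-iodomalonate (epimers at the C–I carbon) | COC(=O)C(I)C(=O)O[C@@H](C=C)c1ccc(OC(=O)C(C)(C)C)c(OC)c1
F2 | step 4 | methyl (4S,5S)-4-(iodomethyl)-5-[3-methoxy-4-(pivaloyloxy)phenyl]-2-oxooxolane-3-carboxylate (epimers at C-3) | COC(=O)C1C(=O)O[C@H](c2ccc(OC(=O)C(C)(C)C)c(OC)c2)[C@H]1CI
F3 | step 2 | racemic 4-(1-hydroxyprop-2-en-1-yl)-2-methoxyphenyl pivalate | C=CC(O)c1ccc(OC(=O)C(C)(C)C)c(OC)c1
F4 | step 2 | 4-[(1R)-1-acetoxyprop-2-en-1-yl]-2-methoxyphenyl pivalate | C=C[C@@H](OC(C)=O)c1ccc(OC(=O)C(C)(C)C)c(OC)c1
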